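**Numbering and remark on the chemistry.** Ring A is the monobrominated ring (C1 OH, C2 ether oxygen, C4 Br). Ring B is the tribrominated ring (C1 OH, C2 ether oxygen, C3, C4 and C6 Br). The target is achiral, so no step has to set or keep a configuration. Compounds: 1 2-phenoxyaniline, 2 hexane-2,5-dione, 3 pyrrole-masked diaryl ether, 4 dilithio species, 5 bis(boronate), 6 pyrrole-masked diol, 7 aminodiol, 8 tribromo aminodiol, 9 diazonium salt, 10 target.

## The problem

Compound 10 consists of two benzene rings joined only through one oxygen, so the whole task is regiochemistry on two arenes. On ring B the bridging oxygen (C2) lies between a hydroxyl (C1) and a bromine (C3). A late aryl–O–aryl coupling at that doubly flanked carbon of a polybrominated ring would be slow and would have to choose among several C–Br bonds. Three bromines (ring B C4 and C6, ring A C4) are ortho or para to a hydroxyl and can come from electrophilic substitution. The ring B C3 bromine is meta to the hydroxyl and cannot, so it needs a placeholder. Aryl bromides do not survive organolithium reagents or hydrogenolysis, so every C–Br bond must be made after the last organometallic step. The electron-rich aminophenol intermediates are sensitive to air and oxidants. An ortho-hydroxy diaryl ether with a leaving group on the other ring's ortho carbon can also close to a dibenzo-1,4-dioxin. The enabling feature is that both hydroxyl-bearing carbons, C1 of ring A and C1 of ring B, are ortho to the bridging oxygen, the positions to which an aryl ether oxygen directs lithiation. An intact diaryl ether can therefore receive both hydroxyls in one operation if ring B C3 is already occupied, and a nitrogen there can later steer bromine to C4 and C6 and then be exchanged for the C3 bromine.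

## Retrosynthesis

**10 to 8 (through 9).** The ring B C3–Br bond is cut first and traced to an aromatic amine by a Sandmeyer reaction through diazonium salt 9. This is the one bromine that electrophilic substitution cannot place. An amine at C3 is also the strongest ortho/para director available and points to C4 and C6. Cutting the diaryl ether bond instead would require coupling at a carbon with two ortho substituents. Precursor 8 differs from 10 only in NH2 for Br. The forward reaction must diazotise a weakly basic, hindered aniline beside two free phenols, and 9 must take up bromine faster than it reacts with ring A.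

**8 to 7.** The three remaining C–Br bonds (ring B C4 and C6, ring A C4) are cut together. On ring B the amine (C3) and the hydroxyl (C1) both activate C4 and C6, and C5 is meta to both. On ring A the hydroxyl directs para to C4. Brominating while the amine is free gives the largest reactivity gap between the rings. Precursor 7 is a halogen-free aminodiol. The forward reaction must put exactly two bromines on ring B and one on ring A, para rather than ortho to the ring A hydroxyl.

**7 to 6.** The amine is traced to its 2,5-dimethylpyrrole. During the organolithium step the nitrogen needs a mask with no N–H, no carbonyl and no acidic C–H. A carbamate or amide would direct lithiation to ring B C4 or be attacked. The dimethylpyrrole is inert to alkyllithiums and is a poor director. The forward reaction is a transoximation that leaves phenols untouched.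

**6 to 3 (through 4 and 5), the key disconnection.** Both aryl C–OH bonds (ring A C1–O and ring B C1–O) are cut at once. The ether oxygen of 3 directs lithiation to one ortho position on each ring, giving dilithio species 4. Borylation gives bis(boronate) 5, and oxidation gives 6. The alternative of joining a catechol derivative to a 2,3-dioxygenated aniline would again require bond formation at a hindered carbon. Precursor 3 has no oxygen function except the bridge. The forward reaction must metalate once per ring and only ortho to oxygen.

**3 to 1 and 2.** The two pyrrole C–N bonds are cut by a Paal–Knorr disconnection to 2-phenoxyaniline 1 and hexane-2,5-dione 2, both commercial. The diaryl ether is bought, and the only demand is complete condensation of an ortho-substituted aniline.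

## Roads not taken

**Alternative 1:** Ring B is carried as a cyclohexane-1,3-dione. The cut is the ring B C1–C2 bond. 5-Bromo-2-methoxyphenol A1 is O-alkylated to the keto ester A2. The enolate at the aryloxymethyl carbon of A2 then attacks the ester, closing the six-membered ring as dione A3. Merits: the crowded aryl–O bond at ring B C2 is made by simple alkylation of a phenol, and the ring A bromine is fixed by the choice of A1. In that last respect this road is better than the chosen plan, which depends on para selectivity in the bromination of 7. Weak points: A3 is four oxidation levels from a tribromophenol. One carbonyl must become C–Br, the ring must be aromatised, and two more bromines placed. All of this happens beside the electron-rich anisole ring A, which competes for electrophilic bromine, and an O-demethylation still follows. Against the certainty at ring A, the chosen plan offers five steps from a bought diaryl ether, each of a classical type.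

**Alternative 2:** The cut is the ring B C2–O and C3–Br bonds. The boryl-substituted aryne released from iodoaryl triflate A4 by halogen–magnesium exchange adds the magnesium salt of A1 next to boron. The resulting arylmagnesium is brominated to give boronate A5. Oxidation of the C–B bond, bromination ortho and para to the new hydroxyl, and demethylation would finish the route. This road is convergent, fixes both the ring B C3 bromine and the ring A bromine, and avoids a diazonium salt. On those counts it is at least as good as the chosen plan. Weak points for this target: the aryloxide of A1 has an ortho substituent and must add at the aryne carbon next to the bulky boronate. It also carries an aryl bromide that must survive the exchange reagent. Trapping an aryne with an oxygen nucleophile and then an electrophile is less secure than with softer nucleophiles. A4 itself needs several steps. The chosen plan answers with commercial starting materials and a key step of a well-established reaction type.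

**Alternative 3:** Ring A is built from acyclic pieces. The cut is the ring A C2–C3 and C5–C6 bonds. Aryloxyacetone A6 condenses twice with 2-bromomalonaldehyde A7 (aldol addition and dehydration at both the methylene and the methyl group), and the ring tautomerises to phenol A8. Merits: the ring A bromine is placed by construction, and the ring B C3 bromine is present from the start. These are the two positions where the chosen plan relies on selectivity and on a Sandmeyer reaction. Weak points: A7 is a base-sensitive α-halo dialdehyde, and the condensation must engage both α-carbons of A6 in the right sense. A8 still lacks the ring B bromines at C4 and C6. In A8 the free phenol is on ring A and the ring B oxygen is methylated, so electrophilic bromine would go to ring A first. A protecting-group exchange would be needed before the last two bromines, which costs the step economy. In 7 of the chosen plan the more activated ring is the one that must take two bromines.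

Key step: step 2

## Route

**Step 1**
Reactants: 1 2-phenoxyaniline; 2 hexane-2,5-dione
Product: 3 2,5-dimethyl-1-(2-phenoxyphenyl)pyrrole
Conditions: 2 (1.2 equiv), p-TsOH·H2O (5 mol %), toluene, reflux, Dean–Stark
Reagents that add atoms: none
Why: Paal–Knorr pyrrole synthesis; the primary aniline condenses twice with the 1,4-diketone under acid catalysis with azeotropic removal of water, giving a mask with no N–H and no C–H acidic enough to interfere with the organolithium step.

**Step 2**
Reactants: 3 2,5-dimethyl-1-(2-phenoxyphenyl)pyrrole
Product: 6 3-(2,5-dimethylpyrrol-1-yl)-2-(2-hydroxyphenoxy)phenol, via dilithio diaryl ether 4 (not isolated), via bis(dimethyl boronate) 5 (not isolated)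
Conditions: n-BuLi (2.6 equiv), TMEDA (2.6 equiv), Et2O/hexane, 0 °C to rt; B(OMe)3 (4 equiv), −78 °C to rt; 30% aq H2O2, 2 M aq NaOH, 0 °C to rt
Reagents that add atoms: hydrogen peroxide, OO
Why: Directed ortho-metalation: n-BuLi, deaggregated by TMEDA, binds to the bridging ether oxygen and removes the inductively acidified ortho proton on each ring, giving dilithio species 4. Trimethyl borate captures both aryllithiums as methoxyborate complexes that lose methoxide to give 5; alkaline hydrogen peroxide then adds hydroperoxide to each boron, the aryl group migrates from boron to oxygen at the ipso carbon, and hydrolysis releases the two phenols of 6. The closest known reaction type is the 2,2'-dilithiation of diphenyl ether with n-BuLi/TMEDA, used to make 2,2'-disubstituted diphenyl ethers, combined with the standard borylation–oxidation of aryllithiums to phenols. No ring is closed and no stereocenter is formed. The step needs site selectivity: on ring B the only free position ortho to oxygen is C1, because C3 carries the pyrrole. Ring B C4, ortho to the pyrrole nitrogen, should not compete, since that nitrogen's lone pair belongs to the aromatic sextet and the pyrrole is twisted out of plane by its methyl groups, so it coordinates lithium poorly. The pyrrole α-positions are blocked by methyl groups, and its β and methyl hydrogens are not acidic enough to compete, which is why this mask tolerates alkyllithiums. The second deprotonation goes to the other ring and not to the second ortho position of ring A because an aryl anion deactivates its own ring; excess base and a long metalation time drive the reaction past the monolithio stage.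

**Step 3**
Reactants: 6 3-(2,5-dimethylpyrrol-1-yl)-2-(2-hydroxyphenoxy)phenol
Product: 7 3-amino-2-(2-hydroxyphenoxy)phenol
Conditions: NH2OH·HCl (10 equiv), Et3N (5 equiv), EtOH/H2O 2:1, reflux, under argon
Reagents that add atoms: none
Why: Transoximation, the standard removal of the 2,5-dimethylpyrrole mask; hydroxylamine opens the pyrrole to the dioxime of hexane-2,5-dione and releases the aniline, while phenols and the diaryl ether are inert.

**Step 4**
Reactants: 7 3-amino-2-(2-hydroxyphenoxy)phenol
Product: 8 3-amino-4,6-dibromo-2-(5-bromo-2-hydroxyphenoxy)phenol
Conditions: NBS (2.0 equiv), MeCN, −20 °C; then NBS (1.0 equiv), 0 °C to rt, dark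
Reagents that add atoms: N-bromosuccinimide, O=C1CCC(=O)N1Br
Why: Electrophilic aromatic bromination; the first two equivalents should go to ring B at C6 (para to NH2, ortho to OH) and C4 (ortho to NH2, para to OH), where both donors reinforce each other and C5 is meta to both. The third equivalent then finds ring A as the only activated ring and should enter para to its hydroxyl (C4), as in the para-bromination of 2-alkoxyphenols.

**Step 5**
Reactants: 8 3-amino-4,6-dibromo-2-(5-bromo-2-hydroxyphenoxy)phenol
Product: 10 3,4,6-tribromo-2-(5-bromo-2-hydroxyphenoxy)phenol, via diazonium bromide 9 (not isolated)
Conditions: NaNO2 (1.1 equiv), 48% aq HBr, AcOH, 0 °C; then added to CuBr (1.5 equiv), 48% aq HBr, 0 to 50 °C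
Reagents that add atoms: hydrobromic acid, Br; CuBr, Br[Cu] (transfers the bromine atom and is regenerated)
Why: Sandmeyer bromination; diazotisation in strong acid keeps the phenols protonated and so suppresses azo coupling, and electron transfer from CuBr gives the aryl radical, which should take bromine from the CuBr2 so formed faster than it adds to ring A. The reaction type is known for weakly basic ortho-halo anilines, for aminophenols and for 2-aryloxyanilines.

## Compound list

1 | 2-phenoxyaniline | Nc1ccccc1Oc1ccccc1 | starting material
2 | hexane-2,5-dione | CC(=O)CCC(C)=O | starting material
3 | 2,5-dimethyl-1-(2-phenoxyphenyl)pyrrole | Cc1ccc(C)n1-c1ccccc1Oc1ccccc1 | intermediate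
4 | 1-[3-lithio-2-(2-lithiophenoxy)phenyl]-2,5-dimethylpyrrole | Cc1ccc(C)n1-c1cccc([Li])c1Oc1ccccc1[Li] | intermediate
5 | 1-[3-(dimethoxyboryl)-2-[2-(dimethoxyboryl)phenoxy]phenyl]-2,5-dimethylpyrrole | Cc1ccc(C)n1-c1cccc(B(OC)OC)c1Oc1ccccc1B(OC)OC | intermediate
6 | 3-(2,5-dimethylpyrrol-1-yl)-2-(2-hydroxyphenoxy)phenol | Cc1ccc(C)n1-c1cccc(O)c1Oc1ccccc1O | intermediate
7 | 3-amino-2-(2-hydroxyphenoxy)phenol | Nc1cccc(O)c1Oc1ccccc1O | intermediate
8 | 3-amino-4,6-dibromo-2-(5-bromo-2-hydroxyphenoxy)phenol | Nc1c(Br)cc(Br)c(O)c1Oc1cc(Br)ccc1O | intermediate
9 | 4,6-dibromo-2-(5-bromo-2-hydroxyphenoxy)-3-hydroxybenzenediazonium bromide | N#[N+]c1c(Br)cc(Br)c(O)c1Oc1cc(Br)ccc1O.[Br-] | intermediate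
10 | 3,4,6-tribromo-2-(5-bromo-2-hydroxyphenoxy)phenol | Oc1ccc(Br)cc1Oc1c(O)c(Br)cc(Br)c1Br | target

## Step count and risk

Total step count: 5. Longest linear sequence: 5 steps (1 to 3 to 6 to 7 to 8 to 10).

**Step 2 (key step).** The most likely failure is incomplete second metalation, which stops at a monolithio species and gives mono-hydroxylated material. Less likely are misdirected deprotonation on ring B next to the pyrrole nitrogen or on a pyrrole methyl group, and oxidative damage to the electron-rich pyrrole during the peroxide stage. The fallback abandons the lithiation and builds the ether with both ring oxygens already in place. It therefore sets out from no numbered compound of the route but from two further commercial compounds. 2-Fluoro-1-methoxy-3-nitrobenzene F1 and 2-methoxyphenol F2 are joined by nucleophilic aromatic substitution (K2CO3, DMF, 90 °C), the nitro group activating the adjacent C–F bond, to give 1-methoxy-2-(2-methoxyphenoxy)-3-nitrobenzene F3. Hydrogenation (H2, Pd/C, EtOAc) gives 3-methoxy-2-(2-methoxyphenoxy)aniline F4. Twofold O-demethylation with BBr3 in CH2Cl2, which leaves the diaryl ether intact, brings the sequence back to the route at compound 7.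

**Step 4.** The concern is loss of site control on ring A. Its hydroxyl activates both C4 and C6, so ortho bromination or a second bromination of ring A may compete with the third equivalent. Oxidation of the aminophenol by the N-bromo imide may also erode the material balance. The fallback separates the two rings in time. It sets out from compound 7, which is treated with only two equivalents of NBS at −20 °C to give 3-amino-4,6-dibromo-2-(2-hydroxyphenoxy)phenol F5. Diazotisation (NaNO2, aq HBr, AcOH) gives 4,6-dibromo-3-hydroxy-2-(2-hydroxyphenoxy)benzenediazonium bromide F6, and CuBr converts it to 3,4,6-tribromo-2-(2-hydroxyphenoxy)phenol F7. Ring B of F7 is fully deactivated and ring A is the only reactive arene, so one equivalent of tetrabutylammonium tribromide, a bulky para-selective brominating agent for phenols, should give the target. The fallback comes back to the route at compound 10.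

**Step 5.** The diazonium group of 9 lies ortho to the aryloxy bridge. It may be captured by the ring A hydroxyl, closing a dibenzo-1,4-dioxin. The derived aryl radical may add to ring A C3 in a Pschorr-type closure to a dibenzofuran. Azo coupling at ring A C6 and simple reduction are further losses. The fallback masks both phenols before diazotisation. It sets out from compound 8, whose hindered and electron-poor amine should not compete with the phenolates for MeI (K2CO3, acetone, rt), giving 4,6-dibromo-2-(5-bromo-2-methoxyphenoxy)-3-methoxyaniline F8. Diazotisation gives 4,6-dibromo-2-(5-bromo-2-methoxyphenoxy)-3-methoxybenzenediazonium bromide F9, which can no longer be trapped by oxygen or couple as a phenol. CuBr in aq HBr then gives 1,2,5-tribromo-3-(5-bromo-2-methoxyphenoxy)-4-methoxybenzene F10. BBr3 in CH2Cl2 removes both methyl groups, and the fallback comes back to the route at compound 10.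

## Further compounds

F1 | step 2 | 2-fluoro-1-methoxy-3-nitrobenzene | COc1cccc([N+](=O)[O-])c1F
F2 | step 2 | 2-methoxyphenol | COc1ccccc1O
F3 | step 2 | 1-methoxy-2-(2-methoxyphenoxy)-3-nitrobenzene | COc1ccccc1Oc1c(OC)cccc1[N+](=O)[O-]
F4 | step 2 | 3-methoxy-2-(2-methoxyphenoxy)aniline | COc1ccccc1Oc1c(N)cccc1OC
F5 | step 4 | 3-amino-4,6-dibromo-2-(2-hydroxyphenoxy)phenol | Nc1c(Br)cc(Br)c(O)c1Oc1ccccc1O
F6 | step 4 | 4,6-dibromo-3-hydroxy-2-(2-hydroxyphenoxy)benzenediazonium bromide | N#[N+]c1c(Br)cc(Br)c(O)c1Oc1ccccc1O.[Br-]
F7 | step 4 | 3,4,6-tribromo-2-(2-hydroxyphenoxy)phenol | Oc1ccccc1Oc1c(O)c(Br)cc(Br)c1Br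
F8 | step 5 | 4,6-dibromo-2-(5-bromo-2-methoxyphenoxy)-3-methoxyaniline | COc1ccc(Br)cc1Oc1c(N)c(Br)cc(Br)c1OC
F9 | step 5 | 4,6-dibromo-2-(5-bromo-2-methoxyphenoxy)-3-methoxybenzenediazonium bromide | COc1ccc(Br)cc1Oc1c([N+]#N)c(Br)cc(Br)c1OC.[Br-]
F10 | step 5 | 1,2,5-tribromo-3-(5-bromo-2-methoxyphenoxy)-4-methoxybenzene | COc1ccc(Br)cc1Oc1c(Br)c(Br)cc(Br)c1OC
A1 | alternative 1 | 5-bromo-2-methoxyphenol | COc1ccc(Br)cc1O
A2 | alternative 1 | methyl 6-(5-bromo-2-methoxyphenoxy)-5-oxohexanoate | COC(=O)CCCC(=O)COc1cc(Br)ccc1OC
A3 | alternative 1 | 2-(5-bromo-2-methoxyphenoxy)cyclohexane-1,3-dione | O=C1CCCC(=O)C1Oc1cc(Br)ccc1OC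
A4 | alternative 2 | 2-iodo-6-(4,4,5,5-tetramethyl-1,3,2-dioxaborolan-2-yl)phenyl trifluoromethanesulfonate | CC1(C)OB(OC1(C)C)c1cccc(I)c1OS(=O)(=O)C(F)(F)F
A5 | alternative 2 | 2-[3-bromo-2-(5-bromo-2-methoxyphenoxy)phenyl]-4,4,5,5-tetramethyl-1,3,2-dioxaborolane | CC1(C)OB(OC1(C)C)c1cccc(Br)c1Oc1cc(Br)ccc1OC
A6 | alternative 3 | 1-(2-bromo-6-methoxyphenoxy)propan-2-one | CC(=O)COc1c(Br)cccc1OC
A7 | alternative 3 | 2-bromomalonaldehyde | O=CC(Br)C=O
A8 | alternative 3 | 4-bromo-2-(2-bromo-6-methoxyphenoxy)phenol | Oc1ccc(Br)cc1Oc1c(Br)cccc1OC
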